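Watch the crystals rather than the clock when this flask is run again.

Z 20 mM; Q 0.74 µM; G 3.4 µM; time 15 d

    Z + Q ⇌ Z.Q (K1 = 110 M⁻¹, k1 = 1.11 × 10⁷ M⁻¹ h⁻¹)
    Z.Q ⇌ Q + L (K2 = 0.042 M, k2 = 12500 h⁻¹)
    E ⇌ L, rate k3*(cs3 - [L]) while solid is left; crystals form when [L] > cs3 (cs3 = 1.5 mM, k3 = 1.67 h⁻¹)
    Q + G ⇌ Q.G, settled at all times (K4 = 3.7 × 10⁶ M⁻¹)

- L is meant together with its E
- solid, in amounts per volume of the solution: E
- run time (flask): 15 d

* amount of L at 15 d, in percent of the Z charged
* amount of L if the flask were left three thousand times as long, in percent of the Z charged

I took the even case as the zero of my scale: an overall constant of one between Z and L splits a charge in solution half and half. The overall constant of this flask, the product of the constants of the first two steps, was 4.62, so the solution by itself gave L a share of 82.2 %.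

I then turned the question round. For a flask that stopped there without crystals, that share would have had to stay below the solubility, which was 7.50 % of the charge. It stood at about ten times that fraction, so crystals had to form.

At balance with solid standing, dissolved L sits at the solubility and Z answers to that dissolved part. This gave me the residue, the fraction of the charge left as free Z once crystals stand, which is the solubility fraction divided by the overall constant: 1.62 %. It marks the end point under thermodynamic control, and I committed to 98.4 % as L with its E. The residue holds no rate constant, so my reckoning said where the flask ends and not when.

The forecast gave 98.4 % at the asked time and 98.4 % for the long stay, on the grounds that “360 h is about 25 time constants, so equilibrium is reached by 15 d”.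

The flask gave 98.4 % and 98.4 %, with Z at 1.6 % of the charge against my residue of 1.62 %. Half of the turnover from Z.Q to Q + L was done by 0.411 d, far sooner than the 15 d allowed, and Z read 1.62 % at 7.50 d and 1.62 % at 15.0 d.

In the neighbour flask charged with 5.0 mM of Z, the solubility was a larger fraction of the charge, and the residue gave 6.49 %. That flask held 6.5 % of its Z at 15.0 d, with 93.5 % as L.

(The numbers of this flask are made up.)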